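**Retrosynthetic overview**
- Feature: in the butenolide ring (O1′, C2′=O, C3′H, C4′–CH3, C5′H on C15) O1′ lies between C2′ and the base-labile C5′. Without O1′ the ring is a trans-2-alkyl-3-methylcyclobutanone, and its C5′–C15 bond is an anti aldol bond.
- Disconnections: C3′=C4′ (selenoxide elimination) ⇐ saturated γ-lactone ⇐ insertion of O1′ (Baeyer–Villiger) ⇐ cyclobutanone ⇐ C15–C5′ aldol of 3-methylcyclobutanone with the labdane E-enal.
- Enal ⇐ C13=C14 (Horner–Wadsworth–Emmons on the 14,15-dinor-13-ketone) and reduction of an 18,6α-lactone; C18–O ⇐ 1,5-hydrogen transfer to a 6α-alkoxyl radical, with C8=C17 masked as its epoxide ⇐ larixyl acetate.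
- Ring order: the decalin comes from the chiral pool; a temporary O6–C18 oxolane/lactone is made in steps 4–5 and opened in step 8; the four-membered ring enters in step 10; the five-membered lactone is formed last, by ring expansion, in step 12.

Key step: step 12

Remark (numbering): labdane numbering C1–C20 is used for the decalin and side chain; primes are used for the four- or five-membered ring (C2′ carbonyl, C3′, C4′ bearing CH3, C5′ bonded to C15, O1′ the lactone oxygen).
Remark (epoxide): the masking epoxide is drawn as the 8α,17-isomer expected from attack anti to the axial C10 methyl; its configuration is of no consequence because the oxygen is removed again.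
Remark (catalyst sense): the (S)-configured catalyst is assigned the (5′S,15S) sense by the usual hydrogen-bonded enamine model; if the opposite sense were found, the (R)-catalyst would be used.

**Step 1**
Reactants: 1 larixyl acetate
Product: 2 6α-acetoxy-14,15-dinorlabd-8(17)-en-13-one
Conditions: KMnO4, acetone/H2O, 0 °C → rt
Reagents that add atoms: none
Why: Permanganate oxidative cleavage of the vinyl carbinol (hydroxylation of the monosubstituted C14=C15 bond, then glycol and α-ketol cleavage down to C13) is the standard degradation of 13-hydroxy-14-ene labdanes to 14,15-dinor-13-ketones and should spare the more hindered exocyclic C8=C17 bond at 0 °C, while the acetate shields O6 and no stereocentre is formed.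

**Step 2**
Reactants: 2 6α-acetoxy-14,15-dinorlabd-8(17)-en-13-one
Product: 3 6α-hydroxy-14,15-dinorlabd-8(17)-en-13-one
Conditions: K2CO3, MeOH, 50 °C
Reagents that add atoms: none
Why: Base-catalysed transesterification (methanolysis) removes the secondary acetate and frees the 6α-hydroxyl that carries the radical relay, leaving ketone, alkene and all stereocentres untouched.

**Step 3**
Reactants: 3 6α-hydroxy-14,15-dinorlabd-8(17)-en-13-one
Product: 4 8α,17-epoxy-6α-hydroxy-14,15-dinorlabdan-13-one
Conditions: mCPBA, NaHCO3, CH2Cl2, 0 °C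
Reagents that add atoms: meta-chloroperbenzoic acid, OOC(=O)c1cccc(Cl)c1
Why: Prilezhaev epoxidation should take the electron-rich 1,1-disubstituted alkene from the α face (the β face is blocked by the axial C10 methyl) much faster than the methyl ketone undergoes Baeyer–Villiger oxidation, and the epoxide masks C8=C17 so that C7 is no longer allylic in step 4 (a 6-oxyl radical would otherwise fragment to an allyl radical) and no alkene meets RuO4 in step 5.

**Step 4**
Reactants: 4 8α,17-epoxy-6α-hydroxy-14,15-dinorlabdan-13-one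
Product: 7 6α,18:8α,17-diepoxy-14,15-dinorlabdan-13-one (oxolane O6–C18 across C4–C5–C6), via 6α-hypoiodite 5 (not isolated), via 18-iodo alcohol 6 (not isolated)
Conditions: PhI(OAc)2, I2, cyclohexane, hν (tungsten lamp), 30 °C
Reagents that add atoms: none
Why: Hypoiodite reaction (alkoxyl-radical 1,5-hydrogen transfer): light cleaves the O–I bond of 5 to the 6α-oxyl radical, whose equatorial C6–O bond lies parallel and peri to the equatorial C4–C18 bond, so it should abstract a C18 hydrogen through a six-membered transition state, iodine transfer gives 6 and intramolecular displacement closes the oxolane, and because only the 4α-methyl is within reach the new C4 stereocentre is fixed.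

**Step 5**
Reactants: 7 6α,18:8α,17-diepoxy-14,15-dinorlabdan-13-one
Product: 9 8α,17-epoxy-13-oxo-14,15-dinorlabdan-18,6α-olide, via 18-hydroxy lactol 8 (not isolated)
Conditions: RuCl3·xH2O (cat.), NaIO4, CCl4/MeCN/pH 7 buffer, rt
Reagents that add atoms: sodium periodate (oxygen delivered through catalytic RuO4), [Na+].[O-]I(=O)(=O)=O
Why: RuO4 oxidation of a cyclic ether to a lactone should attack the exposed C18 methylene and not the axial C6–H, which is screened by the 4β- and 10β-methyl groups, and the substrate holds no alkene at this stage.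

**Step 6**
Reactants: 9 8α,17-epoxy-13-oxo-14,15-dinorlabdan-18,6α-olide
Product: 11 13-oxo-14,15-dinorlabd-8(17)-en-18,6α-olide, via iodohydrin 10 (not isolated)
Conditions: NaI, Zn dust, NaOAc, AcOH, rt
Reagents that add atoms: none
Why: Reductive deoxygenation of an epoxide through its iodohydrin: iodide opens the oxirane at the primary C17 and zinc-induced β-elimination of the vicinal iodo alcohol 10 can only regenerate the C8=C17 bond, while ketone and lactone are inert to zinc in buffered acetic acid.

**Step 7**
Reactants: 11 13-oxo-14,15-dinorlabd-8(17)-en-18,6α-olide; 12 triethyl phosphonoacetate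
Product: 13 ethyl (13E)-labda-8(17),13-dien-18,6α-olid-15-oate
Conditions: NaH, THF, 0 → 60 °C
Reagents that add atoms: none
Why: Horner–Wadsworth–Emmons olefination of the unhindered methyl ketone should give the trisubstituted enoate with the ester trans to the larger C12 chain (E; the minor Z isomer is removed by chromatography), and the lactone carbonyl, which is neopentyl and has no α-hydrogen, does not react.

**Step 8**
Reactants: 13 ethyl (13E)-labda-8(17),13-dien-18,6α-olid-15-oate
Product: 14 (13E)-labda-8(17),13-diene-6α,15,18-triol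
Conditions: LiAlH4, THF, 0 °C → rt; aq. Rochelle salt
Reagents that add atoms: none
Why: Hydride reduction with LiAlH4 takes the β,β-disubstituted enoate by 1,2-addition to the allylic alcohol and opens the lactone to the 6α,18-diol without touching the alkenes or any stereocentre.

**Step 9**
Reactants: 14 (13E)-labda-8(17),13-diene-6α,15,18-triol
Product: 15 (13E)-6α,18-dihydroxylabda-8(17),13-dien-15-al
Conditions: MnO2, CH2Cl2, rt
Reagents that add atoms: none
Why: Manganese dioxide oxidises only the allylic C15 alcohol, so the E-enal should form while the saturated 6α- and 18-hydroxyls stay free.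

**Step 10**
Reactants: 15 (13E)-6α,18-dihydroxylabda-8(17),13-dien-15-al; 16 3-methylcyclobutanone
Product: 18 (4′S,5′S,15S)-anti-aldol adduct (free triol; trans-2-alkyl-3-methylcyclobutanone), via cyclobutenyl enamine 17 (not isolated)
Conditions: (S)-N-(phenylsulfonyl)pyrrolidine-2-carboxamide (20 mol %), 16 (10 equiv), CH2Cl2, 4 °C → rt
Reagents that add atoms: none
Why: Enamine-catalysed direct aldol addition with desymmetrisation of the 3-substituted cyclobutanone: the catalyst forms enamine 17 at the α-carbon whose reacting face is anti to the methyl group (sets C4′, 2,3-trans), the acidic sulfonamide N–H binds the aldehyde in a closed chair-like transition state that gives the anti adduct from the ring (E)-enamine, and the (S)-pyrrolidine fixes the absolute sense at C5′ and C15 (both S), while the β,β-disubstituted enal, a poor conjugate acceptor, reacts at the carbonyl.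

**Step 11**
Reactants: 18 (4′S,5′S,15S)-anti-aldol adduct
Product: 19 6α,15,18-tris(tert-butyldimethylsilyl) ether of the aldol adduct (tris-silylated trans-2-alkyl-3-methylcyclobutanone)
Conditions: TBSOTf, 2,6-lutidine, CH2Cl2, −78 → 0 °C
Reagents that add atoms: tert-butyldimethylsilyl trifluoromethanesulfonate, CC(C)(C)[Si](C)(C)OS(=O)(=O)C(F)(F)F
Why: Silylation with the silyl triflate and a hindered pyridine base should cover the primary C18, the allylic C15 and the hindered 6α-hydroxyl in one operation without enolising the cyclobutanone or inducing retro-aldol cleavage.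

**Step 12**
Reactants: 19 tris-silylated cyclobutanone
Product: 21 tris-silylated (4′S,5′S)-4′-methyl-γ-butyrolactone (O1′ inserted into the C5′–C2′ bond), via Criegee adduct 20 (not isolated)
Conditions: 30% aq. H2O2, NaOH, THF/MeOH, 0 °C; then Na2SO3, pH 5 buffer
Reagents that add atoms: hydrogen peroxide, OO
Why: Hydroperoxide anion adds to the strained C2′ carbonyl to give the Criegee adduct 20, in which the more substituted C5′ migrates from carbon to oxygen with loss of hydroxide, so that O1′ is inserted between C5′ and C2′. The closest known reaction type is the Baeyer–Villiger oxidation of 2-substituted cyclobutanones to γ-lactones with alkaline hydrogen peroxide. The five-membered ring is closed not by cyclisation but by a 1,2-shift that enlarges the four-membered ring by one atom, forming C5′–O1′ and O1′–C2′. No stereocentre is created: C5′ migrates with retention and C15 and C4′ are untouched, so the anti aldol relationship becomes the threo C15/C5′ glycol of the target. The step needs regioselectivity, which the higher substitution of C5′ over C3′H2 secures, and chemoselectivity over three alkenes, which follows because nucleophilic peroxide does not epoxidise unactivated alkenes and only the strained ketone is electrophilic enough to add it. Brief exposure at 0 °C and the acidic quench should keep the β-silyloxy ketone from eliminating and re-close any lactone that is hydrolysed.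

**Step 13**
Reactants: 21 tris-silylated γ-lactone
Product: 23 tris-silylated (3′S)-3′-phenylselanyl lactone (Se trans to the 4′-methyl), via lithium enolate 22 (not isolated)
Conditions: LDA, THF, −78 °C; PhSeBr, −78 °C
Reagents that add atoms: benzeneselenenyl bromide, Br[Se]c1ccccc1
Why: α-Selenenylation of a lactone enolate: LDA deprotonates the only acidic position, C3′, and PhSeBr should attack the enolate anti to the adjacent C4′ methyl, which places selenium cis to H4′ as the syn-elimination requires, and at −78 °C the enolate outruns selenenylation of the alkenes.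

**Step 14**
Reactants: 23 3′-phenylselanyl lactone
Product: 25 6α,15,18-tris(tert-butyldimethylsilyl) ether of the target (C3′=C4′ butenolide), via selenoxide 24 (not isolated)
Conditions: NaIO4, NaHCO3, THF/MeOH/H2O, 0 °C → rt
Reagents that add atoms: none
Why: Selenoxide syn-elimination: periodate oxidises selenium but not alkenes, the selenoxide 24 has H4′ as its only β-hydrogen and should eliminate at room temperature to the C3′=C4′ butenolide, removing the auxiliary C4′ stereocentre under buffered conditions that do not enolise C5′.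

**Step 15**
Reactants: 25 tris-silylated butenolide
Product: 26 target CNP0221530.1
Conditions: HF·pyridine, pyridine, THF, 0 °C → rt
Reagents that add atoms: none
Why: Fluoride-mediated desilylation with pyridine-buffered HF cleaves the three silyl ethers under weakly acidic conditions, so the γ-centre C5′ of the butenolide should not epimerise through the furanolate and no alkene should migrate.

**Compound list**
1 | larixyl acetate, (13S)-6α-acetoxylabda-8(17),14-dien-13-ol | C=C1C[C@H](OC(C)=O)[C@H]2C(C)(C)CCC[C@]2(C)[C@H]1CC[C@](C)(O)C=C | starting material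
2 | 6α-acetoxy-14,15-dinorlabd-8(17)-en-13-one | C=C1C[C@H](OC(C)=O)[C@H]2C(C)(C)CCC[C@]2(C)[C@H]1CCC(C)=O | intermediate
3 | 6α-hydroxy-14,15-dinorlabd-8(17)-en-13-one | C=C1C[C@H](O)[C@H]2C(C)(C)CCC[C@]2(C)[C@H]1CCC(C)=O | intermediate
4 | 8α,17-epoxy-6α-hydroxy-14,15-dinorlabdan-13-one | C1O[C@@]12C[C@H](O)[C@H]3C(C)(C)CCC[C@]3(C)[C@H]2CCC(C)=O | intermediate
5 | 6α-hypoiodite of 4 | C1O[C@@]12C[C@H](OI)[C@H]3C(C)(C)CCC[C@]3(C)[C@H]2CCC(C)=O | intermediate (not isolated)
6 | 18-iodo alcohol, 8α,17-epoxy-6α-hydroxy-18-iodo-14,15-dinorlabdan-13-one | C1O[C@@]12C[C@H](O)[C@H]3[C@](C)(CI)CCC[C@]3(C)[C@H]2CCC(C)=O | intermediate (not isolated)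
7 | 6α,18:8α,17-diepoxy-14,15-dinorlabdan-13-one | C1O[C@@]12C[C@H](O3)[C@H]4[C@](C)(C3)CCC[C@]4(C)[C@H]2CCC(C)=O | intermediate
8 | 18-hydroxy lactol, 6α,18:8α,17-diepoxy-18-hydroxy-14,15-dinorlabdan-13-one (C18 configuration not defined) | C1O[C@@]12C[C@H](O3)[C@H]4[C@](C)(C3O)CCC[C@]4(C)[C@H]2CCC(C)=O | intermediate (not isolated)
9 | 8α,17-epoxy-13-oxo-14,15-dinorlabdan-18,6α-olide | C1O[C@@]12C[C@H](O3)[C@H]4[C@](C)(C3=O)CCC[C@]4(C)[C@H]2CCC(C)=O | intermediate
10 | iodohydrin, 8α-hydroxy-17-iodo-13-oxo-14,15-dinorlabdan-18,6α-olide | IC[C@@]1(O)C[C@H](O3)[C@H]4[C@](C)(C3=O)CCC[C@]4(C)[C@H]1CCC(C)=O | intermediate (not isolated)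
11 | 13-oxo-14,15-dinorlabd-8(17)-en-18,6α-olide | C=C1C[C@H](O2)[C@H]3[C@](C)(C2=O)CCC[C@]3(C)[C@H]1CCC(C)=O | intermediate
12 | triethyl phosphonoacetate | CCOC(=O)CP(=O)(OCC)OCC | starting material
13 | ethyl (13E)-labda-8(17),13-dien-18,6α-olid-15-oate | C=C1C[C@H](O2)[C@H]3[C@](C)(C2=O)CCC[C@]3(C)[C@H]1CC/C(C)=C/C(=O)OCC | intermediate
14 | (13E)-labda-8(17),13-diene-6α,15,18-triol | C=C1C[C@H](O)[C@H]2[C@](C)(CO)CCC[C@]2(C)[C@H]1CC/C(C)=C/CO | intermediate
15 | (13E)-6α,18-dihydroxylabda-8(17),13-dien-15-al | C=C1C[C@H](O)[C@H]2[C@](C)(CO)CCC[C@]2(C)[C@H]1CC/C(C)=C/C=O | intermediate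
16 | 3-methylcyclobutanone | CC1CC(=O)C1 | starting material
17 | cyclobutenyl enamine, (S)-1-[(3S)-3-methylcyclobut-1-en-1-yl]-N-(phenylsulfonyl)pyrrolidine-2-carboxamide, formed from 16 on the catalyst | C[C@H]1CC(N2CCC[C@H]2C(=O)NS(=O)(=O)c2ccccc2)=C1 | intermediate (not isolated)
18 | (4′S,5′S,15S)-anti-aldol adduct (free triol, trans-2-alkyl-3-methylcyclobutanone) | C=C1C[C@H](O)[C@H]2[C@](C)(CO)CCC[C@]2(C)[C@H]1CC/C(C)=C/[C@H](O)[C@H]1C(=O)C[C@@H]1C | intermediate
19 | 6α,15,18-tris(tert-butyldimethylsilyl) ether of 18 | C=C1C[C@H](O[Si](C)(C)C(C)(C)C)[C@H]2[C@](C)(CO[Si](C)(C)C(C)(C)C)CCC[C@]2(C)[C@H]1CC/C(C)=C/[C@H](O[Si](C)(C)C(C)(C)C)[C@H]1C(=O)C[C@@H]1C | intermediate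
20 | Criegee adduct, C2′ hydroxy-hydroperoxide of 19 (C2′ configuration not defined) | C=C1C[C@H](O[Si](C)(C)C(C)(C)C)[C@H]2[C@](C)(CO[Si](C)(C)C(C)(C)C)CCC[C@]2(C)[C@H]1CC/C(C)=C/[C@H](O[Si](C)(C)C(C)(C)C)[C@H]1C(O)(OO)C[C@@H]1C | intermediate (not isolated)
21 | tris-silylated (4′S,5′S)-4′-methyl-γ-butyrolactone | C=C1C[C@H](O[Si](C)(C)C(C)(C)C)[C@H]2[C@](C)(CO[Si](C)(C)C(C)(C)C)CCC[C@]2(C)[C@H]1CC/C(C)=C/[C@H](O[Si](C)(C)C(C)(C)C)[C@H]1OC(=O)C[C@@H]1C | intermediate
22 | lithium enolate of 21 | C=C1C[C@H](O[Si](C)(C)C(C)(C)C)[C@H]2[C@](C)(CO[Si](C)(C)C(C)(C)C)CCC[C@]2(C)[C@H]1CC/C(C)=C/[C@H](O[Si](C)(C)C(C)(C)C)[C@H]1OC(O[Li])=C[C@@H]1C | intermediate (not isolated)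
23 | tris-silylated (3′S)-3′-phenylselanyl lactone | C=C1C[C@H](O[Si](C)(C)C(C)(C)C)[C@H]2[C@](C)(CO[Si](C)(C)C(C)(C)C)CCC[C@]2(C)[C@H]1CC/C(C)=C/[C@H](O[Si](C)(C)C(C)(C)C)[C@H]1OC(=O)[C@@H]([Se]c2ccccc2)[C@@H]1C | intermediate
24 | selenoxide of 23 (Se configuration not defined) | C=C1C[C@H](O[Si](C)(C)C(C)(C)C)[C@H]2[C@](C)(CO[Si](C)(C)C(C)(C)C)CCC[C@]2(C)[C@H]1CC/C(C)=C/[C@H](O[Si](C)(C)C(C)(C)C)[C@H]1OC(=O)[C@@H]([Se](=O)c2ccccc2)[C@@H]1C | intermediate (not isolated)
25 | 6α,15,18-tris(tert-butyldimethylsilyl) ether of the target | C=C1C[C@H](O[Si](C)(C)C(C)(C)C)[C@H]2[C@](C)(CO[Si](C)(C)C(C)(C)C)CCC[C@]2(C)[C@H]1CC/C(C)=C/[C@H](O[Si](C)(C)C(C)(C)C)[C@H]1OC(=O)C=C1C | intermediate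
26 | CNP0221530.1, (13E,15S,5′S)-15-(4′-methyl-2′-oxo-2′,5′-dihydrofuran-5′-yl)labda-8(17),13-diene-6α,15,18-triol | C=C1C[C@H](O)[C@H]2[C@](C)(CO)CCC[C@]2(C)[C@H]1CC/C(C)=C/[C@H](O)[C@H]1OC(=O)C=C1C | target

**Step count**
Total: 15 steps. Longest linear sequence: 15 steps (1 → 26); 12 and 16 enter directly in steps 7 and 10.

**Steps most likely to fail**

Step 10. The catalytic enamine may add too slowly to the weakly electrophilic β,β-disubstituted enal. The catalyst may also be drawn off by condensation with the enal (iminium or dienamine formation), and long reaction times may erode the anti or facial selectivity. The fallback uses a preformed enolate and sets out from 15 and 16. Silylation of 15 (TBSOTf, 2,6-lutidine) would give (13E)-6α,18-bis(tert-butyldimethylsilyloxy)labda-8(17),13-dien-15-al F1. Ketone 16 would be converted with TMSOTf/Et3N into racemic 3-methyl-1-(trimethylsilyloxy)cyclobut-1-ene F2, and this with SiCl4 and catalytic Hg(OAc)2 into 3-methyl-1-(trichlorosilyloxy)cyclobut-1-ene F3. Lewis-base-catalysed aldol addition of excess F3 to F1 with a chiral stilbene-1,2-diamine-derived phosphoramide (the enantiomer that directs to the 15S face) in CH2Cl2 at −78 °C is a known reaction of cyclic ketone trichlorosilyl enolates with conjugated aldehydes. It runs through a closed chair transition state at hexacoordinate silicon and should give the anti adduct, the trichlorosilyl aldolate F4. Of the racemic enolate, the enantiomer whose methyl group lies opposite the catalyst-preferred face should react faster. Aqueous NaHCO3 work-up would give the 6α,18-bis-silylated aldol with free 15-hydroxyl F5, and TBSOTf/2,6-lutidine would convert it into 19, where the route is rejoined.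

Step 4. β-Fragmentation of the 6-oxyl radical (cleavage of C5–C6 or C6–C7), opening of the spiro-epoxide by iodine(I) species or acetic acid, and over-iodination at C18 may compete with hydrogen transfer and ring closure. The fallback is the Barton nitrite photolysis, which needs neither iodine nor acid, and sets out from 4. NOCl in pyridine at −20 °C would give the 6α-nitrite ester F6. Irradiation (Hg lamp, Pyrex, toluene, 0 °C) should transfer NO to C18 by the same six-membered hydrogen shift, giving the 18-nitroso-6α-alcohol F7, which tautomerises on warming in 2-propanol to the 18-oxime F8. Reductive deoximation with aqueous TiCl3/NH4OAc would give the lactol 8, and oxidation with catalytic TPAP and NMO would give 9, where the route is rejoined (this also replaces step 5).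

Step 6. The spiro-epoxide may rearrange under acid (hydride shift to the C17 aldehyde, or elimination to allylic alcohols) before iodide opens it, or the reductive elimination may stall at the iodohydrin. The fallback changes the order of events and the mode of oxygen removal and sets out from 9. The olefination of step 7 is run first on 9 (12, NaH, THF) to give ethyl (13E)-8α,17-epoxylabd-13-en-18,6α-olid-15-oate F9, which no longer carries a ketone. The oxygen is then abstracted with the lower-valent tungsten reagent made from WCl6 and n-BuLi (THF, −78 °C → rt), a known acid-free deoxygenation of hindered epoxides with retention of the carbon skeleton. This would give 13, where the route is rejoined.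

**Further compounds**
F1 | step 10 | (13E)-6α,18-bis(tert-butyldimethylsilyloxy)labda-8(17),13-dien-15-al | C=C1C[C@H](O[Si](C)(C)C(C)(C)C)[C@H]2[C@](C)(CO[Si](C)(C)C(C)(C)C)CCC[C@]2(C)[C@H]1CC/C(C)=C/C=O
F2 | step 10 | 3-methyl-1-(trimethylsilyloxy)cyclobut-1-ene (racemic) | CC1CC(O[Si](C)(C)C)=C1
F3 | step 10 | 3-methyl-1-(trichlorosilyloxy)cyclobut-1-ene (racemic) | CC1CC(O[Si](Cl)(Cl)Cl)=C1
F4 | step 10 | 15-O-trichlorosilyl aldolate of the 6α,18-bis-silylated adduct | C=C1C[C@H](O[Si](C)(C)C(C)(C)C)[C@H]2[C@](C)(CO[Si](C)(C)C(C)(C)C)CCC[C@]2(C)[C@H]1CC/C(C)=C/[C@H](O[Si](Cl)(Cl)Cl)[C@H]1C(=O)C[C@@H]1C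
F5 | step 10 | 6α,18-bis(tert-butyldimethylsilyl) ether of 18 with free 15-hydroxyl | C=C1C[C@H](O[Si](C)(C)C(C)(C)C)[C@H]2[C@](C)(CO[Si](C)(C)C(C)(C)C)CCC[C@]2(C)[C@H]1CC/C(C)=C/[C@H](O)[C@H]1C(=O)C[C@@H]1C
F6 | step 4 | 6α-nitrite ester of 4 | C1O[C@@]12C[C@H](ON=O)[C@H]3C(C)(C)CCC[C@]3(C)[C@H]2CCC(C)=O
F7 | step 4 | 8α,17-epoxy-6α-hydroxy-18-nitroso-14,15-dinorlabdan-13-one | C1O[C@@]12C[C@H](O)[C@H]3[C@](C)(CN=O)CCC[C@]3(C)[C@H]2CCC(C)=O
F8 | step 4 | 8α,17-epoxy-6α-hydroxy-13-oxo-14,15-dinorlabdan-18-al oxime | C1O[C@@]12C[C@H](O)[C@H]3[C@](C)(C=NO)CCC[C@]3(C)[C@H]2CCC(C)=O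
F9 | step 6 | ethyl (13E)-8α,17-epoxylabd-13-en-18,6α-olid-15-oate | C1O[C@@]12C[C@H](O3)[C@H]4[C@](C)(C3=O)CCC[C@]4(C)[C@H]2CC/C(C)=C/C(=O)OCC
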